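The target is cut at C1–C8. Its C9 ketone lies between bridgeheads C1 and C5, and quaternary C8 is bonded to C1, which is the imprint of a C8 shift from a C9 carbinol onto C1. The key step oxidises the C2/C4 diketone of a cis-fused hydrindanol with a trivalent-iodine reagent, and the C9 alkoxide drives C8 onto C1. In one operation the cyclopentane becomes ring A (C1, C9, C5, C6, C7, C8), the fused diketone ring becomes bridged ring B (C1–C5, C9), and the C9 ketone appears. The precursor carries the C7 prenyl, C8 gem-dimethyl, C5 methyl and a free C1 methylene. Bridgehead prenylation and C3 acylation finish the synthesis.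

Key step: step 7

Remark: target numbering (C1 and C5 bridgeheads, C2–C4 diketone bridge, C6–C8 bridge, C9 bridging ketone) is used for all intermediates, and each enol drawn (13, 21) stands for its rapidly equilibrating tautomers.

Step 1
Reactants: 1 2-methylcyclopent-2-en-1-one; 2 4-bromo-2-methylbut-1-ene
Product: 5 (R)-2,2-dimethyl-3-(3-methylbut-3-en-1-yl)cyclopentan-1-one, via Grignard reagent 3 (not isolated), via bromomagnesium enolate 4 (not isolated)
Conditions: Mg, Et2O (2 to 3); Cu(OTf)2 (3 mol%), chiral hydroxyalkyl-imidazolinium salt as NHC precursor (4 mol%), Et2O, −30 °C, slow addition of 3; then MeI, DMPU, −30 °C to rt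
Reagents that add atoms: 4-bromo-2-methylbut-1-ene 2 (through 3), C=C(C)CCBr; iodomethane, CI
Why: Copper-catalysed asymmetric conjugate addition of a primary alkyl Grignard reagent to a 2-substituted cyclopentenone under chiral NHC control is an established reaction class, the ligand enantiomer being chosen so that the alkyl group enters the enone face that gives (R) at C3 (the future C7), and C-methylation of the regiodefined magnesium enolate then builds the non-stereogenic gem-dimethyl carbon (the future C8) in the same flask.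

Step 2
Reactants: 5 (R)-2,2-dimethyl-3-(3-methylbut-3-en-1-yl)cyclopentan-1-one
Product: 6 (S)-2,2-dimethyl-3-(3-methylbut-2-en-1-yl)cyclopentan-1-one
Conditions: chloro[N,N′-bis(3,5-di-tert-butylsalicylidene)-1,2-cyclohexanediaminato]cobalt (3 mol%), PhSiH3 (6 mol%), PhH, rt; AgNO3–SiO2 chromatography
Reagents that add atoms: none
Why: Cobalt-hydride hydrogen-atom-transfer isomerisation moves the 1,1-disubstituted alkene by one position to the more stable trisubstituted prenyl alkene through a tertiary radical and goes no further because the next shift is uphill, while the ketone and the C3 stereocentre are untouched (the descriptor changes by priority only) and residual terminal isomer is removed on silver-nitrate silica.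

Step 3
Reactants: 6 (S)-2,2-dimethyl-3-(3-methylbut-2-en-1-yl)cyclopentan-1-one
Product: 7 (3R)-5-acetyl-2,2-dimethyl-3-(3-methylbut-2-en-1-yl)cyclopentan-1-one (C5 epimers and enol forms)
Conditions: MgBr2·OEt2 (2.5 equiv), i-Pr2NEt (3 equiv), 1-acetylbenzotriazole (1.2 equiv), CH2Cl2, rt
Reagents that add atoms: 1-acetyl-1H-benzotriazole, CC(=O)n1nnc2ccccc12
Why: Soft-enolisation C-acylation (crossed Claisen condensation) can only take place at C5 because the other α-carbon is quaternary, and the product is parked as its magnesium diketonate, which prevents a second acylation; the new C5 centre remains epimerisable and is fixed only in step 4.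

Step 4
Reactants: 7 (3R)-5-acetyl-2,2-dimethyl-3-(3-methylbut-2-en-1-yl)cyclopentan-1-one
Product: 8 (3R,5R)-5-acetyl-2,2,5-trimethyl-3-(3-methylbut-2-en-1-yl)cyclopentan-1-one (acetyl cis to prenyl)
Conditions: MeI (3 equiv), K2CO3 (2 equiv), acetone, rt
Reagents that add atoms: iodomethane, CI
Why: C-Alkylation of the planar potassium diketonate by iodomethane should take place on the ring face anti to the C7 prenyl group, which in the preferred envelope also carries the pseudo-axial C8 methyl, so that the new quaternary C5 has methyl trans and acetyl cis to prenyl (5R), any epimer being separable by chromatography.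

Step 5
Reactants: 8 (3R,5R)-5-acetyl-2,2,5-trimethyl-3-(3-methylbut-2-en-1-yl)cyclopentan-1-one
Product: 9 1-[(1R,4R)-1,3,3-trimethyl-4-(3-methylbut-2-en-1-yl)-2-oxocyclopentyl]butane-1,3-dione
Conditions: MgBr2·OEt2 (2.5 equiv), i-Pr2NEt (3 equiv), 1-acetylbenzotriazole (1.2 equiv), CH2Cl2, rt
Reagents that add atoms: 1-acetyl-1H-benzotriazole, CC(=O)n1nnc2ccccc12
Why: Claisen condensation by soft enolisation: the acetyl methyl is the only enolisable position of this quaternary diketone, so acetyl transfer extends it to the C4–C3–C2–C1 chain and again stops at the magnesium diketonate stage.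

Step 6
Reactants: 9 1-[(1R,4R)-1,3,3-trimethyl-4-(3-methylbut-2-en-1-yl)-2-oxocyclopentyl]butane-1,3-dione
Product: 11 (2R,3aS,7aS)-7a-hydroxy-1,1,3a-trimethyl-2-(3-methylbut-2-en-1-yl)-cis-hydrindane-4,6-dione, via dilithium dienediolate 10 (not isolated)
Conditions: LiN(i-Pr)2 (2.3 equiv), THF, −78 to −20 °C; AcOH quench
Reagents that add atoms: none
Why: Dianion aldol addition: the second equivalent of base removes a terminal C1 proton, and this carbanion adds to the C9 ketone in a 6-(enolexo)-exo-trig closure that can only reach the carbonyl face on which the C5 tether sits, so the C9 carbinol is formed with a cis ring fusion (hydroxyl cis to the C5 methyl, 7aS).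

Step 7
Reactants: 11 (2R,3aS,7aS)-7a-hydroxy-1,1,3a-trimethyl-2-(3-methylbut-2-en-1-yl)-cis-hydrindane-4,6-dione
Product: 13 (1S,5R,7R)-4-hydroxy-5,8,8-trimethyl-7-(3-methylbut-2-en-1-yl)bicyclo[3.3.1]non-3-ene-2,9-dione, via C3 phenyliodonium ylide 12 (not isolated)
Conditions: PhI(OAc)2 (1.3 equiv), KOH (5 equiv), MeOH, 0 °C; aq. HCl work-up
Reagents that add atoms: none
Why: Ligand exchange of the potassium diketonate at trivalent iodine gives the C3-bound iodonium ylide 12, whose tautomer enolised towards C1 is an allyl-type iodane with C1 as its electrophilic terminus. The C9 alkoxide then pushes the C9–C8 bond onto C1 in a vinylogous (SN2′-like) semipinacol 1,2-shift with reductive loss of iodobenzene, the closest known reaction type being the hypervalent-iodine oxidative ring expansion of annulated diketone carbinols to bicyclo[3.3.1]nonane-2,4,9-triones. Ring A (C1, C9, C5, C6, C7, C8) is closed by this suprafacial 1,2-alkyl shift, that is by expansion of the cyclopentane through a three-centre transition state and not by a cyclisation, while ring B only changes from fused to bridged. The new stereocentre C1 is controlled by the cis ring fusion, because C8 can only be delivered to the face of C1 on which it already sits and the bicycle allows a single bridgehead configuration, while C5 and C7 pass through unchanged. The step needs C8 and not C5 to migrate and C1 and not C3 to be attacked: in the cis-fused chair the exocyclic C9–C8 bond is axial and overlaps with the C1 terminus whereas the endocyclic C9–C5 bond cannot, C5 carries an acyl group that lowers its migratory aptitude, and the intramolecular shift should outrun methanol capture at C3. The product leaves the equilibrium as the stable potassium enolate of a cyclic 1,3-diketone.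

Step 8
Reactants: 13 (1S,5R,7R)-4-hydroxy-5,8,8-trimethyl-7-(3-methylbut-2-en-1-yl)bicyclo[3.3.1]non-3-ene-2,9-dione
Product: 14 (1S,5R,7R)-4-methoxy-5,8,8-trimethyl-7-(3-methylbut-2-en-1-yl)bicyclo[3.3.1]non-3-ene-2,9-dione
Conditions: Me3SiCHN2 (2 equiv), MeOH/PhMe, 0 °C to rt
Reagents that add atoms: (trimethylsilyl)diazomethane, C[Si](C)(C)C=[N+]=[N-]
Why: O-Methylation of the acidic enol by diazomethane released in situ gives the vinylogous ester without C3 alkylation and without touching C1, C5 or C7; the isomer methylated on the C4 oxygen, which keeps the C2 ketone next to C1–H, is carried on, and the C2-methoxy regioisomer that may accompany it is separated and hydrolysed back to 13 (aqueous HCl, THF) for another pass.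

Step 9
Reactants: 14 (1S,5R,7R)-4-methoxy-5,8,8-trimethyl-7-(3-methylbut-2-en-1-yl)bicyclo[3.3.1]non-3-ene-2,9-dione; 15 prenyl bromide
Product: 17 (1S,5R,7R)-4-methoxy-5,8,8-trimethyl-1,7-bis(3-methylbut-2-en-1-yl)bicyclo[3.3.1]non-3-ene-2,9-dione, via bridgehead organolithium 16 (not isolated)
Conditions: LiN(i-Pr)2 (1.3 equiv), THF, −78 °C; then 15, −78 to −40 °C
Reagents that add atoms: prenyl bromide 15, CC(C)=CCBr
Why: Bridgehead lithiation–alkylation: C1–H is flanked by the C2 and C9 carbonyl groups and is removed kinetically by the amide base to give a pyramidal, configurationally locked organolithium that attacks prenyl bromide at its primary carbon, so the quaternary C1 is formed with the only configuration the bicycle allows.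

Step 10
Reactants: 17 (1S,5R,7R)-4-methoxy-5,8,8-trimethyl-1,7-bis(3-methylbut-2-en-1-yl)bicyclo[3.3.1]non-3-ene-2,9-dione; 18 isobutyryl chloride
Product: 20 (1R,5R,7R)-4-methoxy-5,8,8-trimethyl-1,7-bis(3-methylbut-2-en-1-yl)-3-(2-methylpropanoyl)bicyclo[3.3.1]non-3-ene-2,9-dione, via C3 vinyllithium 19 (not isolated)
Conditions: lithium 2,2,6,6-tetramethylpiperidide (1.6 equiv), THF, −78 °C; then 18, −78 °C
Reagents that add atoms: isobutyryl chloride 18, CC(C)C(Cl)=O
Why: Vinylic lithiation–acylation: with C1 quaternary, the hindered amide base removes the C3–H lying between the C2 ketone and the methoxy-bearing C4, and the vinyllithium is acylated by isobutyryl chloride (addition–elimination) to install the C3 ketone, the C1 descriptor changing by priority only.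

Step 11
Reactants: 20 (1R,5R,7R)-4-methoxy-5,8,8-trimethyl-1,7-bis(3-methylbut-2-en-1-yl)-3-(2-methylpropanoyl)bicyclo[3.3.1]non-3-ene-2,9-dione
Product: 21 (1R,5R,7R)-4-hydroxy-5,8,8-trimethyl-1,7-bis(3-methylbut-2-en-1-yl)-3-(2-methylpropanoyl)bicyclo[3.3.1]non-3-ene-2,9-dione (CNP0265287.1)
Conditions: LiCl (5 equiv), DMSO, 120 °C; aq. HCl work-up
Reagents that add atoms: none
Why: Krapcho-type demethylation: chloride attacks the O-methyl carbon of the vinylogous ester in an SN2 reaction and releases the delocalised triketone enolate, which is protonated on work-up to the enolised target with all three stereocentres and both prenyl groups untouched.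

Compound list
1 | 2-methylcyclopent-2-en-1-one | CC1=CCCC1=O | starting material
2 | 4-bromo-2-methylbut-1-ene | C=C(C)CCBr | starting material
3 | (3-methylbut-3-en-1-yl)magnesium bromide | C=C(C)CC[Mg]Br | intermediate
4 | bromomagnesium (R)-2-methyl-3-(3-methylbut-3-en-1-yl)cyclopent-1-en-1-olate | C=C(C)CC[C@@H]1CCC(O[Mg]Br)=C1C | intermediate
5 | (R)-2,2-dimethyl-3-(3-methylbut-3-en-1-yl)cyclopentan-1-one | C=C(C)CC[C@@H]1CCC(=O)C1(C)C | intermediate
6 | (S)-2,2-dimethyl-3-(3-methylbut-2-en-1-yl)cyclopentan-1-one | CC(C)=CC[C@@H]1CCC(=O)C1(C)C | intermediate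
7 | (3R)-5-acetyl-2,2-dimethyl-3-(3-methylbut-2-en-1-yl)cyclopentan-1-one (C5 epimers and enol forms) | CC(C)=CC[C@@H]1CC(C(C)=O)C(=O)C1(C)C | intermediate
8 | (3R,5R)-5-acetyl-2,2,5-trimethyl-3-(3-methylbut-2-en-1-yl)cyclopentan-1-one (acetyl cis to prenyl) | CC(C)=CC[C@@H]1C[C@](C)(C(C)=O)C(=O)C1(C)C | intermediate
9 | 1-[(1R,4R)-1,3,3-trimethyl-4-(3-methylbut-2-en-1-yl)-2-oxocyclopentyl]butane-1,3-dione | CC(C)=CC[C@@H]1C[C@](C)(C(=O)CC(C)=O)C(=O)C1(C)C | intermediate
10 | dilithium 1-[(1R,4R)-1,3,3-trimethyl-4-(3-methylbut-2-en-1-yl)-2-oxocyclopentyl]buta-1,3-diene-1,3-diolate | CC(C)=CC[C@@H]1C[C@](C)(C(O[Li])=CC(=C)O[Li])C(=O)C1(C)C | intermediate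
11 | (2R,3aS,7aS)-7a-hydroxy-1,1,3a-trimethyl-2-(3-methylbut-2-en-1-yl)-cis-hydrindane-4,6-dione (indane numbering; hydroxyl cis to the 3a-methyl, prenyl cis to the C4 carbonyl) | CC(C)=CC[C@@H]1C[C@]2(C)C(=O)CC(=O)C[C@]2(O)C1(C)C | intermediate
12 | C3 phenyliodonium ylide of 11 (5-phenyliodonio enolate in indane numbering) | CC(C)=CC[C@@H]1C[C@]2(C)C(=O)C([I+]c3ccccc3)=C([O-])C[C@]2(O)C1(C)C | intermediate
13 | (1S,5R,7R)-4-hydroxy-5,8,8-trimethyl-7-(3-methylbut-2-en-1-yl)bicyclo[3.3.1]non-3-ene-2,9-dione | CC(C)=CC[C@@H]1C[C@@]2(C)C(=O)[C@H](C(=O)C=C2O)C1(C)C | intermediate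
14 | (1S,5R,7R)-4-methoxy-5,8,8-trimethyl-7-(3-methylbut-2-en-1-yl)bicyclo[3.3.1]non-3-ene-2,9-dione | CC(C)=CC[C@@H]1C[C@@]2(C)C(=O)[C@H](C(=O)C=C2OC)C1(C)C | intermediate
15 | prenyl bromide (1-bromo-3-methylbut-2-ene) | CC(C)=CCBr | starting material
16 | C1-lithio derivative of 14 (bridgehead organolithium) | CC(C)=CC[C@@H]1C[C@@]2(C)C(=O)[C@]([Li])(C(=O)C=C2OC)C1(C)C | intermediate
17 | (1S,5R,7R)-4-methoxy-5,8,8-trimethyl-1,7-bis(3-methylbut-2-en-1-yl)bicyclo[3.3.1]non-3-ene-2,9-dione | CC(C)=CC[C@@H]1C[C@@]2(C)C(=O)[C@](CC=C(C)C)(C(=O)C=C2OC)C1(C)C | intermediate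
18 | isobutyryl chloride | CC(C)C(Cl)=O | starting material
19 | C3-lithio derivative of 17 (vinyllithium) | CC(C)=CC[C@@H]1C[C@@]2(C)C(=O)[C@](CC=C(C)C)(C(=O)C([Li])=C2OC)C1(C)C | intermediate
20 | (1R,5R,7R)-4-methoxy-5,8,8-trimethyl-1,7-bis(3-methylbut-2-en-1-yl)-3-(2-methylpropanoyl)bicyclo[3.3.1]non-3-ene-2,9-dione | CC(C)=CC[C@@H]1C[C@@]2(C)C(=O)[C@](CC=C(C)C)(C(=O)C(C(=O)C(C)C)=C2OC)C1(C)C | intermediate
21 | (1R,5R,7R)-4-hydroxy-5,8,8-trimethyl-1,7-bis(3-methylbut-2-en-1-yl)-3-(2-methylpropanoyl)bicyclo[3.3.1]non-3-ene-2,9-dione | CC(C)=CC[C@@H]1C[C@@]2(C)C(=O)[C@](CC=C(C)C)(C(=O)C(C(=O)C(C)C)=C2O)C1(C)C | target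

Total step count: 11
Longest linear sequence: 11 steps (from 1 to 21)

Steps most likely to fail

The first is step 7. The C3 iodonium ylide may be intercepted by methanol or hydroxide at C3, or the β-hydroxy ketone may open by retro-aldol cleavage, before C8 migrates. The fallback sets out from 11 and comes back at 13, and runs the same C9-to-C1 shift as a two-stage β-hydroxy selenide ring expansion. Treatment of 11 with LiN(i-Pr)2 (3.3 equiv, THF, −78 to 0 °C) should give the alkoxide dianion, whose terminal carbon C1 is selenenylated by PhSeCl to give the C1 selenide 7-(phenylselanyl)-11 F1. AgBF4 on Al2O3 in CH2Cl2 then pulls the selenium group off C1 while the C9–C8 bond migrates, which should give 13.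

The second is step 1. Facial discrimination by the copper–NHC catalyst on the five-membered enone may be weak, and proton transfer between enolate and product may blur the methylation. The fallback sets out from 1 and comes back at 6, replacing steps 1 and 2, with auxiliary control in place of catalyst control.
- The chiral reagent trans-2-allyl-1,3-dimethyloctahydro-1H-1,3,2-benzodiazaphosphole 2-oxide F2 is made from trans-N,N′-dimethylcyclohexane-1,2-diamine, allylphosphonic dichloride and Et3N; the diamine enantiomer is chosen to give the (S) adduct.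
- Lithiated F2 (n-BuLi, THF, −78 °C) adds through its γ-carbon to 1, and trapping of the enolate with MeI should give the vinylphosphonamide adduct trans-2-{(E)-3-[(1S)-2,2-dimethyl-3-oxocyclopentyl]prop-1-en-1-yl}-1,3-dimethyloctahydro-1H-1,3,2-benzodiazaphosphole 2-oxide F3.
- Ozonolysis (O3, CH2Cl2/MeOH, −78 °C; Me2S) cleaves the vinylphosphonamide to the keto aldehyde (S)-2-(2,2-dimethyl-3-oxocyclopentyl)acetaldehyde F4.
- A Wittig reaction with isopropylidenetriphenylphosphorane (from isopropyltriphenylphosphonium iodide and n-BuLi), which leaves the hindered ketone alone, gives 6.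

The third is step 9. Deprotonation at the vinylic C3–H may compete with the bridgehead and lead to prenylation at C3. The fallback sets out from 14 and comes back at 17, and blocks C3 first. LiN(i-Pr)2 with Me3SiCl present (THF, −78 °C) should give the vinylsilane 3-(trimethylsilyl)-14 F5. With C3 occupied, LiN(i-Pr)2 followed by prenyl bromide should give 3-(trimethylsilyl)-17 F6, and Bu4NF in THF removes the silyl group to give 17.

Further compounds
F1 | step 7 | 7-(phenylselanyl) derivative of 11 (indane numbering, C7 is C1 of the target; both C7 epimers) | CC(C)=CC[C@@H]1C[C@]2(C)C(=O)CC(=O)C([Se]c3ccccc3)[C@]2(O)C1(C)C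
F2 | step 1 | trans-2-allyl-1,3-dimethyloctahydro-1H-1,3,2-benzodiazaphosphole 2-oxide (one enantiomer; the diamine unit is drawn without its configuration here and in F3) | C=CCP1(=O)N(C)C2CCCCC2N1C
F3 | step 1 | trans-2-{(E)-3-[(1S)-2,2-dimethyl-3-oxocyclopentyl]prop-1-en-1-yl}-1,3-dimethyloctahydro-1H-1,3,2-benzodiazaphosphole 2-oxide | CN1C2CCCCC2N(C)P1(=O)/C=C/C[C@@H]3CCC(=O)C3(C)C
F4 | step 1 | (S)-2-(2,2-dimethyl-3-oxocyclopentyl)acetaldehyde | O=CC[C@@H]1CCC(=O)C1(C)C
F5 | step 9 | 3-(trimethylsilyl) derivative of 14 (configuration as in 14) | CC(C)=CC[C@@H]1C[C@@]2(C)C(=O)[C@H](C(=O)C([Si](C)(C)C)=C2OC)C1(C)C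
F6 | step 9 | 3-(trimethylsilyl) derivative of 17 (configuration as in 17) | CC(C)=CC[C@@H]1C[C@@]2(C)C(=O)[C@](CC=C(C)C)(C(=O)C([Si](C)(C)C)=C2OC)C1(C)C
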